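**Assumptions.** Positions are numbered as in germacranolides (C1–C15). (S)-2-Methylglycidol, 2-(bromomethyl)acrylic acid and angelic acid are taken as purchasable. The C3 hemiketal configuration is taken to be fixed thermodynamically by the cis 3,10-oxygen bridge. The route is a paper design and has not been run.

## Retrosynthetic overview

1. Target ⇐ 3-keto-10-hydroxy macrocycle 28; the THF hemiketal ring forms last, on desilylation.
2. Ten-membered carbocycle ⇐ Nozaki–Hiyama–Kishi closure of C3–C4 from a (Z)-vinyl iodide and a C3 aldehyde.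
3. Seco compound ⇐ Barbier-type union at C7–C8 of bromomethyl-butenolide 10 (C4–C7, C11–C13, C15) with aldehyde 22 (C1–C3, C8–C10, C14); the angelate is installed by Mitsunobu inversion at C8.
4. 10 ⇐ but-2-yn-1-ol (Red-Al/I2, Sharpless epoxidation, RCM); 22 ⇐ (S)-2-methylglycidol (two epoxide openings, proline aminoxylation).
5. Ring order: butenolide (RCM) → α-methylene lactone (unveiled in the coupling) → ten-membered ring (NHK) → THF hemiketal.

## Fragment A (steps 1–8)

**Step 1**
Reactants: 1, but-2-yn-1-ol
Product: 2, (2Z)-3-iodobut-2-en-1-ol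
Conditions: Red-Al, THF, 0 °C → rt; then I2, THF, −78 °C
Reagents that add atoms: iodine, II
Why: Hydroxyl-directed trans-hydroalumination puts Al on C3 cis to CH2OH, and iodinolysis with retention gives the Z vinyl iodide (future C4=C5 geometry).

**Step 2**
Reactants: 2
Product: 3, ethyl (2E,4Z)-5-iodohexa-2,4-dienoate
Conditions: MnO2, Ph3P=CHCO2Et, CH2Cl2, rt
Reagents that add atoms: ethyl (triphenylphosphoranylidene)acetate, CCOC(=O)C=P(c1ccccc1)(c1ccccc1)c1ccccc1
Why: Tandem allylic oxidation/Wittig olefination traps the labile Z-iodoenal in situ; the stabilised ylide gives the 2E alkene.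

**Step 3**
Reactants: 3
Product: 4, (2E,4Z)-5-iodohexa-2,4-dien-1-ol
Conditions: DIBAL-H, CH2Cl2, −78 °C
Reagents that add atoms: none
Why: 1,2-Reduction of the enoate to the allylic alcohol; the vinyl iodide is inert at −78 °C.

**Step 4**
Reactants: 4
Product: 5, [(2R,3R)-3-[(1Z)-2-iodoprop-1-en-1-yl]oxiran-2-yl]methanol
Conditions: Ti(OiPr)4, D-(−)-DET, TBHP, 4 Å MS, CH2Cl2, −20 °C
Reagents that add atoms: tert-butyl hydroperoxide, CC(C)(C)OO
Why: Sharpless asymmetric epoxidation of the proximal E alkene; D-tartrate gives the 2R,3R epoxide, whose C3–O bond becomes the C6–O bond.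

**Step 5**
Reactants: 5
Product: 6, (2S,3R)-2-(iodomethyl)-3-[(1Z)-2-iodoprop-1-en-1-yl]oxirane
Conditions: I2, PPh3, imidazole, Et2O/MeCN, 0 °C
Reagents that add atoms: iodine, II
Why: Appel-type iodination of the primary alcohol; no stereocentre is touched (the C2 descriptor changes only by CIP priority).

**Step 6**
Reactants: 6
Product: 7, (3S,4Z)-5-iodohexa-1,4-dien-3-ol
Conditions: Zn dust, NaI, MeOH, reflux
Reagents that add atoms: none
Why: Zinc inserts into the alkyl C–I bond and β-eliminates with epoxide opening (reductive 1,3-transposition), giving the vinyl carbinol with the C6–O bond intact; the vinyl iodide does not react with unactivated Zn.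

**Step 7**
Reactants: 7; 8, 2-(bromomethyl)acrylic acid
Product: 9, (3S,4Z)-5-iodohexa-1,4-dien-3-yl 2-(bromomethyl)acrylate
Conditions: 8, (COCl)2, cat. DMF, CH2Cl2; then 7, 2,6-lutidine, −20 → 0 °C
Reagents that add atoms: none (all new atoms come from 8)
Why: Acylation via the acid chloride with a hindered base avoids SN2′ attack on the allylic bromide; the carbinol centre is untouched.

**Step 8**
Reactants: 9
Product: 10, (5S)-3-(bromomethyl)-5-[(1Z)-2-iodoprop-1-en-1-yl]furan-2(5H)-one (fragment A)
Conditions: Hoveyda–Grubbs II (5 mol %), toluene, 80 °C, 5 mM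
Reagents that add atoms: none
Why: Ring-closing metathesis between the vinyl group and the acrylate alkene forms the butenolide with loss of ethylene; the trisubstituted iodoalkene is metathesis-inert.

## Fragment B (steps 9–17)

**Step 9**
Reactants: 11, (S)-2-methylglycidol; 12, 1,3-dithiane
Product: 13, (2R)-3-(1,3-dithian-2-yl)-2-methylpropane-1,2-diol
Conditions: 12 (2.3 equiv), n-BuLi, THF, −30 °C; then 11, → 0 °C
Reagents that add atoms: none (C8 comes from 12)
Why: Corey–Seebach dithiane anion opens the epoxide at CH2 (future C9); C10 is not touched, and a Payne shift would lead to the same enantiomer.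

**Step 10**
Reactants: 13
Product: 14, (2R)-2-(1,3-dithian-2-ylmethyl)-2-methyloxirane
Conditions: NaH, N-tosylimidazole, THF, 0 °C → rt
Reagents that add atoms: none
Why: Selective primary sulfonylation followed by intramolecular Williamson closure from the tertiary alkoxide; the C10–O bond is retained.

**Step 11**
Reactants: 14; 15, acetonitrile
Product: 16, (4S)-5-(1,3-dithian-2-yl)-4-hydroxy-4-methylpentanenitrile
Conditions: 15, n-BuLi, THF, −78 °C; then 14, → rt
Reagents that add atoms: none (C2 and C3 come from 15)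
Why: Lithioacetonitrile opens the 2,2-disubstituted epoxide at the CH2 terminus (C1), leaving the tertiary carbinol intact.

**Step 12**
Reactants: 16
Product: 17, (4S)-5-(1,3-dithian-2-yl)-4-methyl-4-(triethylsilyloxy)pentanenitrile
Conditions: TESOTf, 2,6-lutidine, CH2Cl2, −78 → 0 °C
Reagents that add atoms: triethylsilyl triflate, CC[Si](CC)(CC)OS(=O)(=O)C(F)(F)F
Why: Silylation of the tertiary alcohol prevents lactol formation in the next steps.

**Step 13**
Reactants: 17
Product: 18, (4S)-5-(1,3-dithian-2-yl)-4-methyl-4-(triethylsilyloxy)pentanal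
Conditions: DIBAL-H, toluene, −78 °C; aq. Rochelle salt
Reagents that add atoms: water (work-up), O
Why: Partial reduction of the nitrile to the aluminium imine and hydrolysis gives the aldehyde; dithiane and TES ether are inert.

**Step 14**
Reactants: 18
Product: 19, (2S,4S)-5-(1,3-dithian-2-yl)-4-methyl-2-(N-phenylaminooxy)-4-(triethylsilyloxy)pentan-1-ol
Conditions: D-proline (20 mol %), PhNO, DMSO, rt; then NaBH4, EtOH, 0 °C
Reagents that add atoms: nitrosobenzene, O=Nc1ccccc1
Why: Proline-catalysed α-aminoxylation via the enamine; D-proline sets C2 as S under catalyst control, independent of the remote C10 centre, and the labile aldehyde is reduced in situ.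

**Step 15**
Reactants: 19
Product: 20, (2S,4S)-5-(1,3-dithian-2-yl)-4-methyl-4-(triethylsilyloxy)pentane-1,2-diol
Conditions: Zn dust, AcOH/EtOH, rt
Reagents that add atoms: none
Why: Reductive N–O cleavage frees the C2 hydroxyl without touching the stereocentre; Zn is used because Cu(II) could attack the dithiane.

**Step 16**
Reactants: 20
Product: 21, 2-[(2S,4S)-2-methyl-2,4,5-tris(triethylsilyloxy)pentyl]-1,3-dithiane
Conditions: TESCl, imidazole, cat. DMAP, CH2Cl2, 0 °C → rt
Reagents that add atoms: chlorotriethylsilane, CC[Si](CC)(CC)Cl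
Why: Silylation of both remaining hydroxyls; the primary TES ether is later the latent C3 aldehyde.

**Step 17**
Reactants: 21
Product: 22, (3S,5S)-3-methyl-3,5,6-tris(triethylsilyloxy)hexanal (fragment B)
Conditions: MeI, CaCO3, MeCN/H2O 9:1, 45 °C
Reagents that add atoms: water, O
Why: Neutral S-alkylative dithiane hydrolysis releases the C8 aldehyde without cleaving silyl ethers or eliminating the β-silyloxy group.

## Fragment union and endgame (steps 18–23)

**Step 18**
Reactants: 10; 22
Product: 23, seco alcohol (2S,6S,7R,8S,10R): 6,7-trans α-methylene-γ-lactone with the (Z)-2-iodopropenyl group on C6, the C8–C10/C1–C3 chain on C7, free 8-OH (8-epi), and TES ethers at O2, O3, O10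
Conditions: CrCl2 (Ni-free, 3 equiv), THF, 0 °C → rt
Reagents that add atoms: none
Why: Barbier-type (Nozaki–Hiyama) allylation through a Zimmerman–Traxler chair: C7 attacks anti to the C6 substituent (7R, trans lactone), and the ring-locked E-type allylmetal is expected to give the anti (8S) carbinol; Ni-free Cr(II) leaves the vinyl iodide alone.

**Step 19**
Reactants: 23; 24, angelic acid
Product: 25, 8-O-angeloyl seco ester (2S,6S,7R,8R,10R)
Conditions: 24, PPh3, DIAD, toluene, 0 °C → rt
Reagents that add atoms: none (the ester comes from 24)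
Why: Mitsunobu esterification inverts C8 to the required 8R configuration and installs the angelate under neutral conditions that do not isomerise it to tiglate.

**Step 20**
Reactants: 25
Product: 26, C3 aldehyde (2S,6S,7R,8R,10R), with 2-OTES and 10-OTES retained
Conditions: (COCl)2, DMSO, CH2Cl2, −78 → −40 °C; Et3N, → 0 °C
Reagents that add atoms: none
Why: Swern conditions oxidise a primary TES ether directly to the aldehyde while secondary and tertiary TES ethers survive.

**Step 21**
Reactants: 26
Product: 27, ten-membered (4Z)-allylic alcohol (2S,6R,7R,8R,10R; C3 epimer mixture)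
Conditions: CrCl2 (10 equiv), NiCl2 (2 mol %), DMSO/THF, rt, 2 mM
Reagents that add atoms: none
Why: Intramolecular Nozaki–Hiyama–Kishi addition of the vinyl iodide to the aldehyde closes C3–C4 with retention of Z geometry and tolerates the esters; the new C3 centre is removed in the next step.

**Step 22**
Reactants: 27
Product: 28, (4Z)-3-keto macrocycle (2S,6R,7R,8R,10R), 2,10-bis-TES ether
Conditions: Dess–Martin periodinane, NaHCO3, CH2Cl2, 0 °C → rt
Reagents that add atoms: none
Why: Buffered oxidation of the allylic alcohol converges both C3 epimers to the enone without epimerising C2.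

**Step 23**
Reactants: 28
Product: 29, 2β-hydroxy-1-desoxyniveusin A (2S,3S,6R,7R,8R,10S)
Conditions: HF·pyridine, pyridine, THF, 0 °C → rt
Reagents that add atoms: none
Why: Desilylation frees 2-OH and 10-OH; 10-OH adds to the C3 ketone (transannular hemiketalisation), and the cis bridge across the ten-membered ring allows only the 3S hemiketal.

## Compound list

1 | but-2-yn-1-ol | CC#CCO | starting material
2 | (2Z)-3-iodobut-2-en-1-ol | OC/C=C(/C)I | intermediate
3 | ethyl (2E,4Z)-5-iodohexa-2,4-dienoate | CCOC(=O)/C=C/C=C(/C)I | intermediate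
4 | (2E,4Z)-5-iodohexa-2,4-dien-1-ol | OC/C=C/C=C(/C)I | intermediate
5 | [(2R,3R)-3-[(1Z)-2-iodoprop-1-en-1-yl]oxiran-2-yl]methanol | OC[C@H]1O[C@@H]1/C=C(/C)I | intermediate
6 | (2S,3R)-2-(iodomethyl)-3-[(1Z)-2-iodoprop-1-en-1-yl]oxirane | IC[C@H]1O[C@@H]1/C=C(/C)I | intermediate
7 | (3S,4Z)-5-iodohexa-1,4-dien-3-ol | C=C[C@H](O)/C=C(/C)I | intermediate
8 | 2-(bromomethyl)acrylic acid | C=C(CBr)C(=O)O | starting material
9 | (3S,4Z)-5-iodohexa-1,4-dien-3-yl 2-(bromomethyl)acrylate | C=C[C@H](OC(=O)C(=C)CBr)/C=C(/C)I | intermediate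
10 | (5S)-3-(bromomethyl)-5-[(1Z)-2-iodoprop-1-en-1-yl]furan-2(5H)-one | O=C1O[C@H](/C=C(/C)I)C=C1CBr | intermediate (fragment A)
11 | (S)-2-methylglycidol | C[C@]1(CO)CO1 | starting material
12 | 1,3-dithiane | C1CSCSC1 | starting material
13 | (2R)-3-(1,3-dithian-2-yl)-2-methylpropane-1,2-diol | C[C@@](O)(CC1SCCCS1)CO | intermediate
14 | (2R)-2-(1,3-dithian-2-ylmethyl)-2-methyloxirane | C[C@@]1(CC2SCCCS2)CO1 | intermediate
15 | acetonitrile | CC#N | starting material
16 | (4S)-5-(1,3-dithian-2-yl)-4-hydroxy-4-methylpentanenitrile | C[C@@](O)(CC1SCCCS1)CCC#N | intermediate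
17 | (4S)-5-(1,3-dithian-2-yl)-4-methyl-4-(triethylsilyloxy)pentanenitrile | C[C@@](O[Si](CC)(CC)CC)(CC1SCCCS1)CCC#N | intermediate
18 | (4S)-5-(1,3-dithian-2-yl)-4-methyl-4-(triethylsilyloxy)pentanal | C[C@@](O[Si](CC)(CC)CC)(CC1SCCCS1)CCC=O | intermediate
19 | (2S,4S)-5-(1,3-dithian-2-yl)-4-methyl-2-(N-phenylaminooxy)-4-(triethylsilyloxy)pentan-1-ol | C[C@@](O[Si](CC)(CC)CC)(CC1SCCCS1)C[C@H](ONc1ccccc1)CO | intermediate
20 | (2S,4S)-5-(1,3-dithian-2-yl)-4-methyl-4-(triethylsilyloxy)pentane-1,2-diol | C[C@@](O[Si](CC)(CC)CC)(CC1SCCCS1)C[C@H](O)CO | intermediate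
21 | 2-[(2S,4S)-2-methyl-2,4,5-tris(triethylsilyloxy)pentyl]-1,3-dithiane | C[C@@](O[Si](CC)(CC)CC)(CC1SCCCS1)C[C@H](O[Si](CC)(CC)CC)CO[Si](CC)(CC)CC | intermediate
22 | (3S,5S)-3-methyl-3,5,6-tris(triethylsilyloxy)hexanal | O=CC[C@@](C)(O[Si](CC)(CC)CC)C[C@H](O[Si](CC)(CC)CC)CO[Si](CC)(CC)CC | intermediate (fragment B)
23 | seco 8-epi alcohol (2S,6S,7R,8S,10R) | C=C1C(=O)O[C@H](/C=C(/C)I)[C@H]1[C@@H](O)C[C@@](C)(O[Si](CC)(CC)CC)C[C@H](O[Si](CC)(CC)CC)CO[Si](CC)(CC)CC | intermediate
24 | angelic acid, (Z)-2-methylbut-2-enoic acid | C/C=C(/C)C(=O)O | starting material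
25 | seco 8-angelate (2S,6S,7R,8R,10R) | C=C1C(=O)O[C@H](/C=C(/C)I)[C@H]1[C@H](OC(=O)/C(C)=C\C)C[C@@](C)(O[Si](CC)(CC)CC)C[C@H](O[Si](CC)(CC)CC)CO[Si](CC)(CC)CC | intermediate
26 | seco C3 aldehyde (2S,6S,7R,8R,10R) | C=C1C(=O)O[C@H](/C=C(/C)I)[C@H]1[C@H](OC(=O)/C(C)=C\C)C[C@@](C)(O[Si](CC)(CC)CC)C[C@H](O[Si](CC)(CC)CC)C=O | intermediate
27 | macrocyclic (4Z)-3-ol, C3 epimers (2S,6R,7R,8R,10R) | C=C1C(=O)O[C@@H]2/C=C(/C)C(O)[C@@H](O[Si](CC)(CC)CC)C[C@](C)(O[Si](CC)(CC)CC)C[C@@H](OC(=O)/C(C)=C\C)[C@@H]12 | intermediate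
28 | macrocyclic (4Z)-3-ketone (2S,6R,7R,8R,10R) | C=C1C(=O)O[C@@H]2/C=C(/C)C(=O)[C@@H](O[Si](CC)(CC)CC)C[C@](C)(O[Si](CC)(CC)CC)C[C@@H](OC(=O)/C(C)=C\C)[C@@H]12 | intermediate
29 | 2β-hydroxy-1-desoxyniveusin A | C=C1C(=O)O[C@@H]2/C=C(/C)[C@]3(O)O[C@](C)(C[C@@H](OC(=O)/C(C)=C\C)[C@@H]12)C[C@@H]3O | target

## Step count

- Total: 23 steps (fragment A 8, fragment B 9, union and endgame 6).
- Longest linear sequence: 15 steps (steps 9–17, then 18–23), which is 65 % of the total.

## Three steps most likely to fail

1. **Steps 18–19, C8 configuration.** The anti sense of the Barbier addition is a transition-state prediction, and the Mitsunobu inversion is at a hindered carbinol where elimination toward C7 or PPh3 addition to the methylene lactone can compete. Fallback: replace the ring-locked bromide 10 by an open-chain (Z)-2-(bromomethyl)-2-enoate with O6 silyl-protected. Its Z-type chair gives the syn (8R) alcohol directly; acylate with retention (angelic acid, 2,4,6-trichlorobenzoyl chloride, Et3N, DMAP) and close the 6,7-lactone after desilylation.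

2. **Step 21, NHK closure of the ten-membered ring.** Oligomerisation or failure to cyclise is the usual problem at this ring size. Fallback: form C3–C4 earlier as an intermolecular vinyl-metal addition, and close the carbocycle instead at C4=C5 by ring-closing metathesis. The RCM substrate would be a C3 isopropenyl ketone held as its 3,10-methyl ketal (which pre-folds the chain) with a C6 vinyl group.

3. **Step 8, RCM of the 2-(bromomethyl)acrylate.** The allylic bromide, the hindered 1,1-disubstituted alkene or ester transposition may interfere. Fallback: acylate 7 with acryloyl chloride, close the simple butenolide by RCM, then add C13 by Morita–Baylis–Hillman hydroxymethylation (aqueous HCHO, imidazole) and convert to the bromide with PBr3.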